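The synthesis rests on cutting C7–C8 of the side chain (C7 = benzylic carbinol on ring A, C8 = carbon bearing the ring-B aryl ether oxygen, C9 = methyl). Both carbons carry oxygen and are natural acceptors. C8 is therefore turned into a donor by raising C9 to the acyl level. The precursor is the N-(aryloxyacetyl)oxazolidinone of the finished tetrahydrofuran phenol. Its Z-boron enolate adds to veratraldehyde in an Evans syn glycolate aldol. One operation joins both halves and sets 7R,8R, exploiting the threo O7/O8 pair flanked by C9. The acyl carbon is then reduced to methyl. The cis,trans,cis-tetrahydrofuran arises by crotylboration, directed hydroformylation and arylzinc–oxocarbenium coupling.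

Key step: step 7

Assumption: compounds 2 and 14 and the catalyst (S)-TRIP [(S)-3,3'-bis(2,4,6-triisopropylphenyl)-1,1'-binaphthyl-2,2'-diyl hydrogen phosphate] are taken as catalogue items. The tetrahydrofuran is numbered O1, C2 (ring-B side) to C5 (veratryl side).

Step 1
Reactants: 1 3,4-dimethoxybenzaldehyde (veratraldehyde); 2 (Z)-crotylboronic acid pinacol ester
Product: 4 (1S,2R)-1-(3,4-dimethoxyphenyl)-2-methylbut-3-en-1-ol, via pinacol borate 3 (not isolated)
Conditions: (S)-TRIP (5 mol %), 4 Å MS, toluene, −30 °C; aq. NaHCO3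
Reagents that add atoms: none
Why: Chiral-phosphoric-acid-catalysed crotylboration (type I allylboration), in which the closed chair transition state turns the Z-crotyl geometry into the syn relationship and the (S)-catalyst, hydrogen-bonded to a boronate oxygen and the formyl H, should direct attack to the Si face, setting 1S,2R (the future C5 and C4).

Step 2
Reactants: 4 (1S,2R)-1-(3,4-dimethoxyphenyl)-2-methylbut-3-en-1-ol
Product: 6 (3R,4R,5S)-5-(3,4-dimethoxyphenyl)-3,4-dimethyltetrahydrofuran-2-ol (anomer mixture), via C3-epimeric lactol mixture 5 (not isolated)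
Conditions: Rh(CO)2(acac) (1 mol %), Ph2POMe (10 mol %), CO/H2 (1:1, 30 bar), 4 Å MS, THF, 40 °C; vent, then DBU (0.2 equiv), rt
Reagents that add atoms: carbon monoxide, [C-]#[O+]
Why: Rh-catalysed hydroformylation of a homoallylic alcohol with a catalytic, reversibly bound phosphinite directing group, in which a six-membered chelate places the formyl group on the internal alkene carbon, the γ-hydroxy aldehyde closes to the lactol, and base equilibration through the open aldehyde moves the new C3 methyl trans to the C4 methyl (3R).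

Step 3
Reactants: 6 (3R,4R,5S)-5-(3,4-dimethoxyphenyl)-3,4-dimethyltetrahydrofuran-2-ol
Product: 7 (3R,4R,5S)-5-(3,4-dimethoxyphenyl)-3,4-dimethyl-2-(phenylsulfonyl)tetrahydrofuran (C2 epimer mixture)
Conditions: PhSO2H, CaCl2, CH2Cl2, 0 °C to rt
Reagents that add atoms: benzenesulfinic acid, O=S(O)c1ccccc1
Why: Acid-mediated exchange of the anomeric hydroxyl for sulfinate (S-alkylation via the oxocarbenium ion, water bound by CaCl2) gives the 2-sulfonyl cyclic ether, in which C3–C5 are untouched and the C2 mixture is irrelevant because C2 is ionised again in step 5.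

Step 4
Reactants: 8 4-bromo-2-methoxyphenol
Product: 9 (4-bromo-2-methoxyphenoxy)(tert-butyl)dimethylsilane
Conditions: TBSCl, imidazole, DMF, rt
Reagents that add atoms: tert-butyldimethylsilyl chloride, CC(C)(C)[Si](C)(C)Cl
Why: Standard imidazole-promoted O-silylation masks the phenol so that the aryl bromide can be metalated, and no stereocentre is involved.

Step 5
Reactants: 7 (3R,4R,5S)-5-(3,4-dimethoxyphenyl)-3,4-dimethyl-2-(phenylsulfonyl)tetrahydrofuran; 9 (4-bromo-2-methoxyphenoxy)(tert-butyl)dimethylsilane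
Product: 13 tert-butyl{4-[(2S,3R,4R,5S)-5-(3,4-dimethoxyphenyl)-3,4-dimethyltetrahydrofuran-2-yl]-2-methoxyphenoxy}dimethylsilane, via aryllithium 10 (not isolated), via arylzinc bromide 11 (not isolated), via oxocarbenium ion 12 (not isolated)
Conditions: 9, n-BuLi, THF, −78 °C; ZnBr2, −78 °C to rt; then 7, THF, rt
Reagents that add atoms: none
Why: Organozinc substitution of a 2-sulfonyl cyclic ether, in which the zinc salts ionise 7 to 12 and the arylzinc attacks from the inside of the envelope that keeps both methyl groups pseudo-equatorial, anti to the C5 aryl and C4 methyl groups, which should set C2 as S (2,3-cis, 2,5-trans).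

Step 6
Reactants: 13 tert-butyl{4-[(2S,3R,4R,5S)-5-(3,4-dimethoxyphenyl)-3,4-dimethyltetrahydrofuran-2-yl]-2-methoxyphenoxy}dimethylsilane; 14 (S)-4-benzyl-3-(chloroacetyl)oxazolidin-2-one
Product: 16 (S)-4-benzyl-3-(2-{4-[(2S,3R,4R,5S)-5-(3,4-dimethoxyphenyl)-3,4-dimethyltetrahydrofuran-2-yl]-2-methoxyphenoxy}acetyl)oxazolidin-2-one, via caesium phenoxide 15 (not isolated)
Conditions: CsF, DMF, 0 °C to rt
Reagents that add atoms: none
Why: One-pot fluoride desilylation and Williamson ether synthesis, in which the liberated phenoxide displaces the activated α-chloride irreversibly whereas acyl transfer from the imide to phenoxide is reversible, and no stereocentre is touched.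

Step 7
Reactants: 16 (S)-4-benzyl-3-(2-{4-[(2S,3R,4R,5S)-5-(3,4-dimethoxyphenyl)-3,4-dimethyltetrahydrofuran-2-yl]-2-methoxyphenoxy}acetyl)oxazolidin-2-one; 1 3,4-dimethoxybenzaldehyde
Product: 19 (S)-4-benzyl-3-[(2S,3R)-3-(3,4-dimethoxyphenyl)-2-{4-[(2S,3R,4R,5S)-5-(3,4-dimethoxyphenyl)-3,4-dimethyltetrahydrofuran-2-yl]-2-methoxyphenoxy}-3-hydroxypropanoyl]oxazolidin-2-one, via Z-boron enolate 17 (not isolated), via boron aldolate 18 (not isolated)
Conditions: Bu2BOTf (1.05 equiv), Et3N, CH2Cl2, −78 to 0 °C; 1, −78 to 0 °C; pH 7 buffer, MeOH, H2O2, 0 °C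
Reagents that add atoms: none
Why: Soft enolisation of imide 16 with Bu2BOTf/Et3N gives the Z-boron enolate 17 (O–B and aryloxy group cis), which binds aldehyde 1 at boron and forms the C7–C8 bond through a closed six-membered Zimmerman–Traxler chair to give aldolate 18, released as 19 by the oxidative work-up. The closest known reaction type is the Evans syn aldol of N-(alkoxyacetyl)- and N-(aryloxyacetyl)oxazolidinones with aromatic aldehydes, and no ring of the product is closed in this step. The relative configuration (O7/O8 syn, i.e. threo) is controlled by the Z-enolate geometry together with the equatorial position of the veratryl group in the chair. The absolute configuration is controlled by the (S)-benzyl group of the auxiliary, which in the dipole-opposed conformer of the boron-bound enolate shields one enolate face, so that C8 is formed as 2S in 19 (8R once C9 is methyl) and the Si face of the aldehyde is attacked (7R). The four ring stereocentres lie too far from the reacting carbons to exert any influence, which is why reagent control is used and no matched/mismatched problem is expected. The step needs site-selective enolisation and survival of the acid-sensitive benzylic ethers: the imide CH2 is the only acidic C–H, aldehyde 1 cannot enolise, and near-stoichiometric Bu2BOTf, amine buffering and low temperature keep free Lewis acid away from the tetrahydrofuran.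

Step 8
Reactants: 19 the syn aldol adduct
Product: 20 (1R,2R)-1-(3,4-dimethoxyphenyl)-2-{4-[(2S,3R,4R,5S)-5-(3,4-dimethoxyphenyl)-3,4-dimethyltetrahydrofuran-2-yl]-2-methoxyphenoxy}propane-1,3-diol
Conditions: LiBH4, THF, 0 °C
Reagents that add atoms: none
Why: Reductive cleavage of the Evans auxiliary, in which borohydride attacks the more electrophilic exocyclic imide carbonyl and reduces it through the aldehyde to the primary alcohol, so C9 drops to the alcohol level while C7 and C8 are not touched.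

Step 9
Reactants: 20 the (1R,2R)-1,3-diol
Product: 21 (2R,3R)-3-(3,4-dimethoxyphenyl)-2-{4-[(2S,3R,4R,5S)-5-(3,4-dimethoxyphenyl)-3,4-dimethyltetrahydrofuran-2-yl]-2-methoxyphenoxy}-3-hydroxypropyl 4-methylbenzenesulfonate
Conditions: TsCl, pyridine, CH2Cl2, 0 °C
Reagents that add atoms: p-toluenesulfonyl chloride, Cc1ccc(S(=O)(=O)Cl)cc1
Why: Chemoselective sulfonylation, in which the unhindered primary C9 hydroxyl should react much faster than the crowded secondary benzylic C7 hydroxyl, and no stereocentre is involved.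

Step 10
Reactants: 21 the primary tosylate
Product: 22 (1R,2R)-1-(3,4-dimethoxyphenyl)-2-{4-[(2S,3R,4R,5S)-5-(3,4-dimethoxyphenyl)-3,4-dimethyltetrahydrofuran-2-yl]-2-methoxyphenoxy}propan-1-ol (CNP0286615.1)
Conditions: LiEt3BH, THF, 0 °C to rt
Reagents that add atoms: none
Why: SN2 displacement of the primary tosylate by the strongly nucleophilic triethylborohydride converts C9 into the methyl group, and since only C9 reacts the 7R,8R centres are retained.

Compound list
1 | 3,4-dimethoxybenzaldehyde | COc1ccc(C=O)cc1OC | starting material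
2 | (Z)-crotylboronic acid pinacol ester | C/C=C\CB1OC(C)(C)C(C)(C)O1 | starting material
3 | pinacol borate of alcohol 4 | CC1(C)OB(O[C@H](c2ccc(OC)c(OC)c2)[C@H](C)C=C)OC1(C)C | intermediate
4 | (1S,2R)-1-(3,4-dimethoxyphenyl)-2-methylbut-3-en-1-ol | O[C@H](c1ccc(OC)c(OC)c1)[C@H](C)C=C | intermediate
5 | (4R,5S)-5-(3,4-dimethoxyphenyl)-3,4-dimethyltetrahydrofuran-2-ol, C3 epimer and anomer mixture | OC1O[C@H](c2ccc(OC)c(OC)c2)[C@H](C)C1C | intermediate
6 | (3R,4R,5S)-5-(3,4-dimethoxyphenyl)-3,4-dimethyltetrahydrofuran-2-ol, anomer mixture | OC1O[C@H](c2ccc(OC)c(OC)c2)[C@H](C)[C@H]1C | intermediate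
7 | (3R,4R,5S)-5-(3,4-dimethoxyphenyl)-3,4-dimethyl-2-(phenylsulfonyl)tetrahydrofuran, C2 mixture | O=S(=O)(c1ccccc1)C1O[C@H](c2ccc(OC)c(OC)c2)[C@H](C)[C@H]1C | intermediate
8 | 4-bromo-2-methoxyphenol | COc1cc(Br)ccc1O | starting material
9 | (4-bromo-2-methoxyphenoxy)(tert-butyl)dimethylsilane | COc1cc(Br)ccc1O[Si](C)(C)C(C)(C)C | intermediate
10 | 4-(tert-butyldimethylsilyloxy)-3-methoxyphenyllithium | COc1cc([Li])ccc1O[Si](C)(C)C(C)(C)C | intermediate
11 | 4-(tert-butyldimethylsilyloxy)-3-methoxyphenylzinc bromide | COc1cc([Zn]Br)ccc1O[Si](C)(C)C(C)(C)C | intermediate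
12 | (3R,4R,5S)-5-(3,4-dimethoxyphenyl)-3,4-dimethyl-4,5-dihydro-3H-furan-1-ium (oxocarbenium ion) | C1=[O+][C@H](c2ccc(OC)c(OC)c2)[C@H](C)[C@H]1C | intermediate
13 | tert-butyl{4-[(2S,3R,4R,5S)-5-(3,4-dimethoxyphenyl)-3,4-dimethyltetrahydrofuran-2-yl]-2-methoxyphenoxy}dimethylsilane | COc1cc([C@H]2O[C@H](c3ccc(OC)c(OC)c3)[C@H](C)[C@H]2C)ccc1O[Si](C)(C)C(C)(C)C | intermediate
14 | (S)-4-benzyl-3-(chloroacetyl)oxazolidin-2-one | O=C(CCl)N1C(=O)OC[C@@H]1Cc1ccccc1 | starting material
15 | caesium 4-[(2S,3R,4R,5S)-5-(3,4-dimethoxyphenyl)-3,4-dimethyltetrahydrofuran-2-yl]-2-methoxyphenoxide | COc1cc([C@H]2O[C@H](c3ccc(OC)c(OC)c3)[C@H](C)[C@H]2C)ccc1[O-].[Cs+] | intermediate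
16 | (S)-4-benzyl-3-(2-{4-[(2S,3R,4R,5S)-5-(3,4-dimethoxyphenyl)-3,4-dimethyltetrahydrofuran-2-yl]-2-methoxyphenoxy}acetyl)oxazolidin-2-one | COc1cc([C@H]2O[C@H](c3ccc(OC)c(OC)c3)[C@H](C)[C@H]2C)ccc1OCC(=O)N1C(=O)OC[C@@H]1Cc1ccccc1 | intermediate
17 | (Z)-dibutylboron enolate of 16 | CCCCB(CCCC)O/C(=C\Oc1ccc([C@H]2O[C@H](c3ccc(OC)c(OC)c3)[C@H](C)[C@H]2C)cc1OC)N1C(=O)OC[C@@H]1Cc1ccccc1 | intermediate
18 | dibutylboron aldolate of 19 | COc1ccc([C@@H](OB(CCCC)CCCC)[C@@H](C(=O)N2C(=O)OC[C@@H]2Cc2ccccc2)Oc2ccc([C@H]3O[C@H](c4ccc(OC)c(OC)c4)[C@H](C)[C@H]3C)cc2OC)cc1OC | intermediate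
19 | (S)-4-benzyl-3-[(2S,3R)-3-(3,4-dimethoxyphenyl)-2-{4-[(2S,3R,4R,5S)-5-(3,4-dimethoxyphenyl)-3,4-dimethyltetrahydrofuran-2-yl]-2-methoxyphenoxy}-3-hydroxypropanoyl]oxazolidin-2-one | COc1ccc([C@@H](O)[C@@H](C(=O)N2C(=O)OC[C@@H]2Cc2ccccc2)Oc2ccc([C@H]3O[C@H](c4ccc(OC)c(OC)c4)[C@H](C)[C@H]3C)cc2OC)cc1OC | intermediate
20 | (1R,2R)-1-(3,4-dimethoxyphenyl)-2-{4-[(2S,3R,4R,5S)-5-(3,4-dimethoxyphenyl)-3,4-dimethyltetrahydrofuran-2-yl]-2-methoxyphenoxy}propane-1,3-diol | COc1ccc([C@@H](O)[C@@H](CO)Oc2ccc([C@H]3O[C@H](c4ccc(OC)c(OC)c4)[C@H](C)[C@H]3C)cc2OC)cc1OC | intermediate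
21 | (2R,3R)-3-(3,4-dimethoxyphenyl)-2-{4-[(2S,3R,4R,5S)-5-(3,4-dimethoxyphenyl)-3,4-dimethyltetrahydrofuran-2-yl]-2-methoxyphenoxy}-3-hydroxypropyl 4-methylbenzenesulfonate | COc1ccc([C@@H](O)[C@@H](COS(=O)(=O)c2ccc(C)cc2)Oc2ccc([C@H]3O[C@H](c4ccc(OC)c(OC)c4)[C@H](C)[C@H]3C)cc2OC)cc1OC | intermediate
22 | (1R,2R)-1-(3,4-dimethoxyphenyl)-2-{4-[(2S,3R,4R,5S)-5-(3,4-dimethoxyphenyl)-3,4-dimethyltetrahydrofuran-2-yl]-2-methoxyphenoxy}propan-1-ol | COc1ccc([C@@H](O)[C@@H](C)Oc2ccc([C@H]3O[C@H](c4ccc(OC)c(OC)c4)[C@H](C)[C@H]3C)cc2OC)cc1OC | target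

Total step count: 10. Longest linear sequence: 9 (steps 1, 2, 3, 5, 6, 7, 8, 9, 10). Step 4 is the only side-branch step.

Steps most likely to fail

Step 7. The boron Lewis acid may open the electron-rich benzylic C–O bonds of the tetrahydrofuran, which would epimerise the cis,trans,cis array. Addition to the deactivated aldehyde may also be slow, so that retro-aldol erodes the diastereomer ratio. The fallback still forms C7–C8, but as a base-mediated acylation, and sets both stereocentres afterwards in a dynamic reduction. It sets out from 13. CsF and methyl bromoacetate in DMF should give methyl 2-{4-[(2S,3R,4R,5S)-5-(3,4-dimethoxyphenyl)-3,4-dimethyltetrahydrofuran-2-yl]-2-methoxyphenoxy}acetate F1. LiHMDS (2 equiv) and 3,4-dimethoxybenzoyl chloride at −78 °C should give the β-keto ester F2, whose C8 is configurationally labile. Asymmetric transfer hydrogenation with dynamic kinetic resolution [RuCl(p-cymene)((S,S)-TsDPEN), HCO2H/Et3N] is known to give syn products from α-alkoxy-β-keto esters. It should funnel both epimers into the syn (2S,3R)-hydroxy ester F3. LiBH4 reduces F3 to diol 20, where the route is rejoined.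

Step 2. Branched regiocontrol may be incomplete at the allylically branched alkene, giving linear aldehyde or alkene isomerisation. Equilibration at C3 may also be incomplete. The fallback builds the same lactol by stepwise oxidation and enolate alkylation and sets out from 4.
- 9-BBN followed by NaOH/H2O2 should give (1S,2R)-1-(3,4-dimethoxyphenyl)-2-methylbutane-1,4-diol F4.
- TEMPO/PhI(OAc)2 oxidative lactonisation should give (4R,5S)-5-(3,4-dimethoxyphenyl)-4-methyldihydrofuran-2(3H)-one F5.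
- LiHMDS/MeI at −78 °C should alkylate the enolate anti to the C4 methyl and give (3R,4R,5S)-5-(3,4-dimethoxyphenyl)-3,4-dimethyldihydrofuran-2(3H)-one F6.
- DIBAL-H at −78 °C returns to lactol 6.

Step 10. The hydride may act as a base, causing E2 elimination toward the enol ether. It may also attack at sulfur, cleaving the S–O bond back to the diol. Either process would compete with substitution next to the branched C8. The fallback replaces the polar substitution by a radical dehalogenation and sets out from 20. Appel-type iodination (I2, PPh3, imidazole) of the primary hydroxyl should give (1R,2S)-1-(3,4-dimethoxyphenyl)-2-{4-[(2S,3R,4R,5S)-5-(3,4-dimethoxyphenyl)-3,4-dimethyltetrahydrofuran-2-yl]-2-methoxyphenoxy}-3-iodopropan-1-ol F7. Concentrated Bu3SnH/AIBN in toluene at 80 °C, where hydrogen transfer should outrun loss of aryloxyl, leads to 22.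

Further compounds
F1 | step 7 | methyl 2-{4-[(2S,3R,4R,5S)-5-(3,4-dimethoxyphenyl)-3,4-dimethyltetrahydrofuran-2-yl]-2-methoxyphenoxy}acetate | COC(=O)COc1ccc([C@H]2O[C@H](c3ccc(OC)c(OC)c3)[C@H](C)[C@H]2C)cc1OC
F2 | step 7 | methyl 3-(3,4-dimethoxyphenyl)-2-{4-[(2S,3R,4R,5S)-5-(3,4-dimethoxyphenyl)-3,4-dimethyltetrahydrofuran-2-yl]-2-methoxyphenoxy}-3-oxopropanoate (C2 epimer mixture) | COC(=O)C(Oc1ccc([C@H]2O[C@H](c3ccc(OC)c(OC)c3)[C@H](C)[C@H]2C)cc1OC)C(=O)c1ccc(OC)c(OC)c1
F3 | step 7 | methyl (2S,3R)-3-(3,4-dimethoxyphenyl)-2-{4-[(2S,3R,4R,5S)-5-(3,4-dimethoxyphenyl)-3,4-dimethyltetrahydrofuran-2-yl]-2-methoxyphenoxy}-3-hydroxypropanoate | COc1ccc([C@@H](O)[C@@H](C(=O)OC)Oc2ccc([C@H]3O[C@H](c4ccc(OC)c(OC)c4)[C@H](C)[C@H]3C)cc2OC)cc1OC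
F4 | step 2 | (1S,2R)-1-(3,4-dimethoxyphenyl)-2-methylbutane-1,4-diol | O[C@H](c1ccc(OC)c(OC)c1)[C@H](C)CCO
F5 | step 2 | (4R,5S)-5-(3,4-dimethoxyphenyl)-4-methyldihydrofuran-2(3H)-one | O=C1O[C@H](c2ccc(OC)c(OC)c2)[C@H](C)C1
F6 | step 2 | (3R,4R,5S)-5-(3,4-dimethoxyphenyl)-3,4-dimethyldihydrofuran-2(3H)-one | O=C1O[C@H](c2ccc(OC)c(OC)c2)[C@H](C)[C@H]1C
F7 | step 10 | (1R,2S)-1-(3,4-dimethoxyphenyl)-2-{4-[(2S,3R,4R,5S)-5-(3,4-dimethoxyphenyl)-3,4-dimethyltetrahydrofuran-2-yl]-2-methoxyphenoxy}-3-iodopropan-1-ol | COc1ccc([C@@H](O)[C@@H](CI)Oc2ccc([C@H]3O[C@H](c4ccc(OC)c(OC)c4)[C@H](C)[C@H]3C)cc2OC)cc1OC
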